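O1–C2 and C3–I are cut together, which opens ring C to an aryl ynone. Before that, the two O-benzyl masks and the C5 O-methyl mask are put back and C3–O is traced to C3–I. C3–C4 is then cut to an acetylide and an aldehyde, and C4–C4a and the terminal alkyne carbon go back to one-carbon reagents.
The enabling feature lies in ring A: O1 (on C8a) and the C5 oxygen are both ortho to C4a, and C6, C7 and C8 all bear OMe. Ring A can therefore enter as a mirror-symmetric pentamethoxyphenyl group with two interchangeable ortho OMe groups, and C3 of ring C needs a heteroatom exactly where the cyclisation electrophile lands.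
In the forward direction rings A and B are bought as arenes and elaborated to pentamethoxybenzaldehyde (steps 1–4) and a benzylated arylacetylene (steps 5–8). These are joined and oxidised to the ynone (steps 9–10), and ring C, the only ring made, closes in step 11.
The endgame is C3–I to C3–OH to C3–OMe, then peri-selective 5-O-demethylation and hydrogenolysis (steps 12–15).
There is no stereochemistry to set: the only stereocentre of the route is a racemic carbinol, and oxidation removes it.

Key step: step 11

Remark on the chemistry: the target has no stereogenic element, so it is a single achiral compound and no enantiocontrol is required.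

Step 1
Reactants: 1 3,4,5-trimethoxyphenol
Product: 3 6-hydroxy-2,3,4-trimethoxybenzaldehyde, via aryl iminium chloride 2 (not isolated)
Conditions: POCl3, DMF, 0 °C → rt; then ice–H2O
Reagents that add atoms: N,N-dimethylformamide, CN(C)C=O (formyl CH); water, O (formyl O); phosphoryl chloride, O=P(Cl)(Cl)Cl (chloride of 2 only)
Why: In this Vilsmeier–Haack formylation the chloroiminium ion can only attack one of the two equivalent free positions ortho to the phenol, because the para position carries OMe, so hydrolysis of 2 should give a single salicylaldehyde.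

Step 2
Reactants: 3 6-hydroxy-2,3,4-trimethoxybenzaldehyde
Product: 5 3,4,5-trimethoxybenzene-1,2-diol, via aryl formate 4 (not isolated)
Conditions: 30% H2O2 (1.1 equiv), aq NaOH, N2, 0 °C → rt; then dil. HCl
Reagents that add atoms: hydrogen peroxide, OO
Why: In this Dakin oxidation hydroperoxide adds to the aldehyde, the very electron-rich aryl group migrates to oxygen and formate 4 is saponified in the same medium, while exclusion of air and near-stoichiometric peroxide protect the catechol from over-oxidation.

Step 3
Reactants: 5 3,4,5-trimethoxybenzene-1,2-diol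
Product: 6 pentamethoxybenzene
Conditions: MeI, K2CO3, DMF, N2, rt → 40 °C (crude 5 used at once)
Reagents that add atoms: iodomethane, CI
Why: This is a double Williamson ether synthesis on an unhindered catechol, carried out at once under nitrogen so that quinone formation cannot compete.

Step 4
Reactants: 6 pentamethoxybenzene
Product: 8 pentamethoxybenzaldehyde, via pentamethoxyphenyllithium 7 (not isolated)
Conditions: n-BuLi, TMEDA, THF, 0 °C; DMF, −78 °C → rt; H2O
Reagents that add atoms: N,N-dimethylformamide, CN(C)C=O; n-butyllithium, [Li]CCCC (lithium of 7 only)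
Why: In this directed ortho-metalation and formylation the only ring hydrogen lies between two methoxy groups that acidify it and coordinate lithium, and DMF holds 7 as a hemiaminal alkoxide that releases the aldehyde only on hydrolysis.

Step 5
Reactants: 9 methyl 3,5-dihydroxy-4-methoxybenzoate
Product: 10 methyl 3,5-bis(benzyloxy)-4-methoxybenzoate
Conditions: BnBr, K2CO3, DMF, 60 °C
Reagents that add atoms: benzyl bromide, BrCc1ccccc1
Why: Williamson benzylation of the two equivalent phenols installs groups that tolerate hydride, organometallics, ICl and base and leave at the end by hydrogenolysis.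

Step 6
Reactants: 10 methyl 3,5-bis(benzyloxy)-4-methoxybenzoate
Product: 11 [3,5-bis(benzyloxy)-4-methoxyphenyl]methanol
Conditions: LiAlH4, THF, 0 °C → rt; aq NaOH work-up
Reagents that add atoms: none
Why: Hydride reduction of an aromatic ester to the benzylic alcohol touches neither the aryl ethers nor the benzyl ethers.

Step 7
Reactants: 11 [3,5-bis(benzyloxy)-4-methoxyphenyl]methanol
Product: 12 3,5-bis(benzyloxy)-4-methoxybenzaldehyde
Conditions: activated MnO2, CH2Cl2, rt
Reagents that add atoms: none
Why: Manganese dioxide oxidation is selective for benzylic alcohols and stops at the aldehyde.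

Step 8
Reactants: 12 3,5-bis(benzyloxy)-4-methoxybenzaldehyde
Product: 13 1,3-bis(benzyloxy)-5-ethynyl-2-methoxybenzene
Conditions: dimethyl (1-diazo-2-oxopropyl)phosphonate, K2CO3, MeOH–THF, rt
Reagents that add atoms: dimethyl (1-diazo-2-oxopropyl)phosphonate, COP(=O)(OC)C(=[N+]=[N-])C(C)=O
Why: In this Ohira–Bestmann variant of the Seyferth–Gilbert homologation the diazophosphonate anion olefinates the non-enolisable aromatic aldehyde, and loss of nitrogen with a 1,2-hydrogen shift gives the terminal alkyne under mild base.

Step 9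
Reactants: 13 1,3-bis(benzyloxy)-5-ethynyl-2-methoxybenzene; 8 pentamethoxybenzaldehyde
Product: 15 3-[3,5-bis(benzyloxy)-4-methoxyphenyl]-1-(pentamethoxyphenyl)prop-2-yn-1-ol (racemic), via lithium acetylide 14 (not isolated)
Conditions: n-BuLi, THF, −78 °C; then 8, −78 → 0 °C; H2O
Reagents that add atoms: n-butyllithium, [Li]CCCC (lithium of 14 only)
Why: The slim lithium acetylide adds 1,2 to a non-enolisable aldehyde despite its two ortho substituents, and the new carbinol centre forms as a racemate, which does not matter because step 10 removes it.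

Step 10
Reactants: 15 3-[3,5-bis(benzyloxy)-4-methoxyphenyl]-1-(pentamethoxyphenyl)prop-2-yn-1-ol
Product: 16 3-[3,5-bis(benzyloxy)-4-methoxyphenyl]-1-(pentamethoxyphenyl)prop-2-yn-1-one
Conditions: activated MnO2, CH2Cl2, rt
Reagents that add atoms: none
Why: The alcohol is both benzylic and propargylic, so manganese dioxide oxidation should give the ynone under neutral conditions that leave the Michael acceptor intact.

Step 11
Reactants: 16 3-[3,5-bis(benzyloxy)-4-methoxyphenyl]-1-(pentamethoxyphenyl)prop-2-yn-1-one; 17 iodine monochloride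
Product: 19 3',5'-bis(benzyloxy)-3-iodo-5,6,7,8,4'-pentamethoxyflavone, via methyloxonium chloride 18 (not isolated)
Conditions: ICl (1.1 equiv, slow addition), CH2Cl2, −78 °C; aq Na2S2O3
Reagents that add atoms: iodine monochloride 17, ClI
Why: ICl transfers I+ to the triple bond of 16, and the resulting iodonium ion is polarised so that the positive charge sits on the alkyne carbon bonded to ring B, which is both β to the carbonyl group and benzylic to an alkoxy-substituted arene. One ortho methoxy oxygen of the pentamethoxyphenyl ketone attacks that carbon anti to iodine and closes ring C in the 6-endo-dig mode (O1–C2 and C3–I are formed), which gives methyloxonium chloride 18; chloride then removes the methyl group by SN2 attack, so chloromethane leaves and the neutral γ-pyrone 19 remains. The closest known reaction type is the ICl-induced demethylative iodocyclisation of 2-methoxyaryl alkynyl ketones to 3-iodochromones. No stereocentre is created. Three selectivities are needed: 6-endo over 5-exo closure, secured by the ynone polarisation because attack at the α-carbon would build charge next to the carbonyl group; a single regioisomer, secured by the mirror symmetry of ring A because either ortho OMe gives the same product and the other one becomes the C5 methoxy group; and alkyne over arene iodination, secured because ring A has no C–H bond, ring B is deactivated by conjugation with the ynone, and only about one equivalent of ICl is added at −78 °C.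

Step 12
Reactants: 19 3',5'-bis(benzyloxy)-3-iodo-5,6,7,8,4'-pentamethoxyflavone
Product: 22 3',5'-bis(benzyloxy)-3-hydroxy-5,6,7,8,4'-pentamethoxyflavone, via 3-magnesioflavone 20 (not isolated), via flavon-3-ylboronate 21 (not isolated)
Conditions: i-PrMgCl·LiCl, THF, −40 °C; B(OMe)3, −40 → 0 °C; 30% H2O2, AcOH, 0 °C → rt
Reagents that add atoms: hydrogen peroxide, OO; isopropylmagnesium chloride, CC(C)[Mg]Cl (MgCl of 20 only); trimethyl borate, COB(OC)OC (B(OMe)2 of 21 only)
Why: Iodine–magnesium exchange on the sp2 C–I bond is faster at −40 °C than addition to the hindered pyrone, and the sequence of 3-metalated flavone, borate capture and peroxide-induced 1,2-shift from boron to oxygen is an established way to flavonols.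

Step 13
Reactants: 22 3',5'-bis(benzyloxy)-3-hydroxy-5,6,7,8,4'-pentamethoxyflavone
Product: 23 3',5'-bis(benzyloxy)-3,5,6,7,8,4'-hexamethoxyflavone
Conditions: MeI, K2CO3, acetone, reflux
Reagents that add atoms: iodomethane, CI
Why: The acidic 3-hydroxy group is the only free OH in the molecule, so this Williamson O-methylation has one site.

Step 14
Reactants: 23 3',5'-bis(benzyloxy)-3,5,6,7,8,4'-hexamethoxyflavone
Product: 25 3',5'-bis(benzyloxy)-5-hydroxy-3,6,7,8,4'-pentamethoxyflavone, via boron chelate 24 (not isolated)
Conditions: BCl3 (1.1 equiv, 1 M in CH2Cl2), CH2Cl2, −78 → −20 °C; then H2O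
Reagents that add atoms: boron trichloride, ClB(Cl)Cl (BCl2 of 24 only)
Why: In this chelation-directed Lewis-acid ether cleavage the single equivalent of BCl3 is bound by the strongly basic pyrone carbonyl oxygen, and chloride removes the peri 5-methyl group because this yields a six-membered boron chelate, favoured over the five-membered one through the 3-OMe group.

Step 15
Reactants: 25 3',5'-bis(benzyloxy)-5-hydroxy-3,6,7,8,4'-pentamethoxyflavone
Product: 26 5,3',5'-trihydroxy-3,6,7,8,4'-pentamethoxyflavone
Conditions: H2 (1 atm), 10% Pd/C, EtOAc–MeOH, rt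
Reagents that add atoms: none
Why: Catalytic hydrogenolysis cleaves both aryl benzyl ethers, while the tetrasubstituted, vinylogous-ester C2=C3 bond of the flavone is not reduced at atmospheric pressure.

Compound list
1 | 3,4,5-trimethoxyphenol | COc1cc(O)cc(OC)c1OC | starting material
2 | [(6-hydroxy-2,3,4-trimethoxyphenyl)methylidene]dimethylammonium chloride (formed and consumed in the flask) | C[N+](C)=Cc1c(O)cc(OC)c(OC)c1OC.[Cl-] | intermediate
3 | 6-hydroxy-2,3,4-trimethoxybenzaldehyde | O=Cc1c(O)cc(OC)c(OC)c1OC | intermediate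
4 | 6-hydroxy-2,3,4-trimethoxyphenyl formate (formed and consumed in the flask) | O=COc1c(O)cc(OC)c(OC)c1OC | intermediate
5 | 3,4,5-trimethoxybenzene-1,2-diol | Oc1cc(OC)c(OC)c(OC)c1O | intermediate
6 | pentamethoxybenzene | COc1cc(OC)c(OC)c(OC)c1OC | intermediate
7 | (pentamethoxyphenyl)lithium (formed and consumed in the flask) | [Li]c1c(OC)c(OC)c(OC)c(OC)c1OC | intermediate
8 | pentamethoxybenzaldehyde | O=Cc1c(OC)c(OC)c(OC)c(OC)c1OC | intermediate
9 | methyl 3,5-dihydroxy-4-methoxybenzoate | COC(=O)c1cc(O)c(OC)c(O)c1 | starting material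
10 | methyl 3,5-bis(benzyloxy)-4-methoxybenzoate | COC(=O)c1cc(OCc2ccccc2)c(OC)c(OCc2ccccc2)c1 | intermediate
11 | [3,5-bis(benzyloxy)-4-methoxyphenyl]methanol | OCc1cc(OCc2ccccc2)c(OC)c(OCc2ccccc2)c1 | intermediate
12 | 3,5-bis(benzyloxy)-4-methoxybenzaldehyde | O=Cc1cc(OCc2ccccc2)c(OC)c(OCc2ccccc2)c1 | intermediate
13 | 1,3-bis(benzyloxy)-5-ethynyl-2-methoxybenzene | C#Cc1cc(OCc2ccccc2)c(OC)c(OCc2ccccc2)c1 | intermediate
14 | lithium [3,5-bis(benzyloxy)-4-methoxyphenyl]acetylide (formed and consumed in the flask) | [Li]C#Cc1cc(OCc2ccccc2)c(OC)c(OCc2ccccc2)c1 | intermediate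
15 | 3-[3,5-bis(benzyloxy)-4-methoxyphenyl]-1-(pentamethoxyphenyl)prop-2-yn-1-ol (racemic) | COc1c(OC)c(OC)c(C(O)C#Cc2cc(OCc3ccccc3)c(OC)c(OCc3ccccc3)c2)c(OC)c1OC | intermediate
16 | 3-[3,5-bis(benzyloxy)-4-methoxyphenyl]-1-(pentamethoxyphenyl)prop-2-yn-1-one | COc1c(OC)c(OC)c(C(=O)C#Cc2cc(OCc3ccccc3)c(OC)c(OCc3ccccc3)c2)c(OC)c1OC | intermediate
17 | iodine monochloride | ClI | starting material
18 | 2-[3,5-bis(benzyloxy)-4-methoxyphenyl]-3-iodo-5,6,7,8-tetramethoxy-1-methyl-4-oxo-4H-chromen-1-ium chloride (formed and consumed in the flask) | C[O+]1C(c2cc(OCc3ccccc3)c(OC)c(OCc3ccccc3)c2)=C(I)C(=O)c2c(OC)c(OC)c(OC)c(OC)c21.[Cl-] | intermediate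
19 | 3',5'-bis(benzyloxy)-3-iodo-5,6,7,8,4'-pentamethoxyflavone | COc1c(OCc2ccccc2)cc(-c2oc3c(OC)c(OC)c(OC)c(OC)c3c(=O)c2I)cc1OCc1ccccc1 | intermediate
20 | [3',5'-bis(benzyloxy)-5,6,7,8,4'-pentamethoxyflavon-3-yl]magnesium chloride (formed and consumed in the flask) | COc1c(OCc2ccccc2)cc(-c2oc3c(OC)c(OC)c(OC)c(OC)c3c(=O)c2[Mg]Cl)cc1OCc1ccccc1 | intermediate
21 | dimethyl [3',5'-bis(benzyloxy)-5,6,7,8,4'-pentamethoxyflavon-3-yl]boronate (formed and consumed in the flask) | COc1c(OCc2ccccc2)cc(-c2oc3c(OC)c(OC)c(OC)c(OC)c3c(=O)c2B(OC)OC)cc1OCc1ccccc1 | intermediate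
22 | 3',5'-bis(benzyloxy)-3-hydroxy-5,6,7,8,4'-pentamethoxyflavone | COc1c(OCc2ccccc2)cc(-c2oc3c(OC)c(OC)c(OC)c(OC)c3c(=O)c2O)cc1OCc1ccccc1 | intermediate
23 | 3',5'-bis(benzyloxy)-3,5,6,7,8,4'-hexamethoxyflavone | COc1c(OCc2ccccc2)cc(-c2oc3c(OC)c(OC)c(OC)c(OC)c3c(=O)c2OC)cc1OCc1ccccc1 | intermediate
24 | 3',5'-bis(benzyloxy)-5-(dichloroboryloxy)-3,6,7,8,4'-pentamethoxyflavone, boron also coordinated by the C4 carbonyl oxygen (formed and consumed in the flask) | COc1c(OCc2ccccc2)cc(-c2oc3c(OC)c(OC)c(OC)c(OB(Cl)Cl)c3c(=O)c2OC)cc1OCc1ccccc1 | intermediate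
25 | 3',5'-bis(benzyloxy)-5-hydroxy-3,6,7,8,4'-pentamethoxyflavone | COc1c(OCc2ccccc2)cc(-c2oc3c(OC)c(OC)c(OC)c(O)c3c(=O)c2OC)cc1OCc1ccccc1 | intermediate
26 | 5,3',5'-trihydroxy-3,6,7,8,4'-pentamethoxyflavone | COc1c(O)cc(-c2oc3c(OC)c(OC)c(OC)c(O)c3c(=O)c2OC)cc1O | target

Total step count: 15.
Longest linear sequence: 11 steps (steps 1–4 and 9–15 from 1; the branch from 9 through steps 5–8 and 9–15 is equally long).

Steps most likely to fail

Step 11. Ring B may be iodinated. ICl may also simply add across the triple bond because the crowded ortho methoxy oxygen engages too slowly. The fallback separates ring closure from C3 functionalisation and sets out from 16.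
- One equivalent of BCl3 in CH2Cl2 at −78 °C binds to the ketone and cleaves one of the two equivalent ortho methyl ethers. This gives 2-{3-[3,5-bis(benzyloxy)-4-methoxyphenyl]prop-2-ynoyl}-3,4,5,6-tetramethoxyphenyl dichloroborinate F1.
- Aqueous work-up converts it into 3-[3,5-bis(benzyloxy)-4-methoxyphenyl]-1-(2-hydroxy-3,4,5,6-tetramethoxyphenyl)prop-2-yn-1-one F2.
- Catalytic DMAP in DMF adds the free phenol to the ynone in the 6-endo sense and should give 3',5'-bis(benzyloxy)-5,6,7,8,4'-pentamethoxyflavone F3.
- LDA in THF at −78 °C removes H3 to give [3',5'-bis(benzyloxy)-5,6,7,8,4'-pentamethoxyflavon-3-yl]lithium F4.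
- B(OMe)3 converts this into boronate 21, where the route is rejoined. Oxidation as in step 12 then leads to 22.

Step 12. The 3-magnesiated chromone may open by β-elimination of the aryloxide. It may also be protonated before boron capture, or the Grignard reagent may add to the pyrone. The fallback avoids any carbanion at C3 and sets out from 19.
- Miyaura borylation (B2pin2, PdCl2(dppf), KOAc, dioxane, 80 °C) should give 3',5'-bis(benzyloxy)-5,6,7,8,4'-pentamethoxy-3-(4,4,5,5-tetramethyl-1,3,2-dioxaborolan-2-yl)flavone F5.
- Oxidation with NaBO3·4H2O in THF–H2O at rt comes back to the route at 22.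

Step 14. Free Lewis acid may cleave the benzyl ethers, with C-benzylation of the electron-rich rings. A second demethylation at the 3-OMe or 6-OMe group is also possible. The fallback reverses the order of the last two operations, replaces the Lewis acid by a Brønsted acid and sets out from 23.
- Hydrogenolysis (H2, Pd/C, EtOAc–MeOH) should give 3',5'-dihydroxy-3,5,6,7,8,4'-hexamethoxyflavone F6.
- Heating in ethanolic HCl then removes only the 5-methyl group. This is the most acid-labile ether of polymethoxyflavones because the protonated carbonyl group activates it and the resulting phenol is locked by a hydrogen bond. The product is 26.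

Further compounds
F1 | step 11 | 2-{3-[3,5-bis(benzyloxy)-4-methoxyphenyl]prop-2-ynoyl}-3,4,5,6-tetramethoxyphenyl dichloroborinate | COc1c(OB(Cl)Cl)c(C(=O)C#Cc2cc(OCc3ccccc3)c(OC)c(OCc3ccccc3)c2)c(OC)c(OC)c1OC
F2 | step 11 | 3-[3,5-bis(benzyloxy)-4-methoxyphenyl]-1-(2-hydroxy-3,4,5,6-tetramethoxyphenyl)prop-2-yn-1-one | COc1c(O)c(C(=O)C#Cc2cc(OCc3ccccc3)c(OC)c(OCc3ccccc3)c2)c(OC)c(OC)c1OC
F3 | step 11 | 3',5'-bis(benzyloxy)-5,6,7,8,4'-pentamethoxyflavone | COc1c(OCc2ccccc2)cc(-c2cc(=O)c3c(OC)c(OC)c(OC)c(OC)c3o2)cc1OCc1ccccc1
F4 | step 11 | [3',5'-bis(benzyloxy)-5,6,7,8,4'-pentamethoxyflavon-3-yl]lithium | COc1c(OCc2ccccc2)cc(-c2oc3c(OC)c(OC)c(OC)c(OC)c3c(=O)c2[Li])cc1OCc1ccccc1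
F5 | step 12 | 3',5'-bis(benzyloxy)-5,6,7,8,4'-pentamethoxy-3-(4,4,5,5-tetramethyl-1,3,2-dioxaborolan-2-yl)flavone | COc1c(OCc2ccccc2)cc(-c2oc3c(OC)c(OC)c(OC)c(OC)c3c(=O)c2B2OC(C)(C)C(C)(C)O2)cc1OCc1ccccc1
F6 | step 14 | 3',5'-dihydroxy-3,5,6,7,8,4'-hexamethoxyflavone | COc1c(O)cc(-c2oc3c(OC)c(OC)c(OC)c(OC)c3c(=O)c2OC)cc1O
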